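Ring A (C1 OMe, C2 H, C3 OH) bears three contiguous carbon substituents: identical 4-hydroxybenzyl groups on C4 and C6, on either side of the two-carbon bridge on C5. This ortho/ipso/ortho′ pattern is that of one 3,5-dioxygenated aryl iodide, so C4–CH2, C6–CH2 and C5–CH= are disconnected together. A palladium/norbornene relay should benzylate both C–H bonds next to iodine with one benzylic chloride, then end in a Heck coupling with the ring B styrene. Three skeletal bonds form and no ring closes. The precursor is plain 1-benzyloxy-3-iodo-5-methoxybenzene, carrying only oxygen substituents. Benzyl ethers on all five phenols let a single hydrogenation deliver the target.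

Key step: step 6

Assumption: the target has no stereocentre, and the E geometry of the alkene made in the key step is erased on saturation. Palladium-bound species of catalytic cycles are described in words and not counted as compounds.

Design remark: one commercial benzylic chloride supplies all three 4-hydroxybenzyl groups. It acts twice as the electrophile of the key step and once, after zinc insertion, as the nucleophile that builds the ring B fragment.

Step 1
Reactants: 1 1-iodo-3,5-dimethoxybenzene
Product: 2 3-iodo-5-methoxyphenol
Conditions: NaSEt (1.5 equiv), DMF, 110 °C, argon, dark; then 1 M HCl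
Reagents that add atoms: none
Why: Thiolate-mediated SN2 demethylation of an aryl methyl ether should stop after one methyl group, because the negative charge then residing on the ring oxygen makes the second aryloxide a much poorer leaving group, and the carbon–iodine bond of this electron-rich ring does not undergo SNAr.

Step 2
Reactants: 2 3-iodo-5-methoxyphenol
Product: 3 1-benzyloxy-3-iodo-5-methoxybenzene
Conditions: BnBr, K2CO3, DMF, 25 °C
Reagents that add atoms: benzyl bromide, BrCc1ccccc1
Why: Williamson ether synthesis of a phenol with a primary benzylic bromide under mild carbonate base, to which the aryl iodide and the methyl ether are inert.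

Step 3
Reactants: 4 5-bromo-2-iodophenol
Product: 5 2-benzyloxy-4-bromo-1-iodobenzene
Conditions: BnBr, K2CO3, DMF, 25 °C
Reagents that add atoms: benzyl bromide, BrCc1ccccc1
Why: Williamson ether synthesis again; neither aryl halide reacts with K2CO3 or BnBr at ambient temperature.

Step 4
Reactants: 5 2-benzyloxy-4-bromo-1-iodobenzene; 6 4-(benzyloxy)benzyl chloride
Product: 8 2-benzyloxy-1-[4-(benzyloxy)benzyl]-4-bromobenzene, via 4-(benzyloxy)benzylzinc chloride 7 (not isolated)
Conditions: 6 (1.25 equiv), Zn dust, LiCl, THF, 25 °C; then 5, Pd(PPh3)4 (3 mol %), THF, 25 °C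
Reagents that add atoms: zinc, [Zn] (retained only in intermediate 7)
Why: LiCl-assisted zinc insertion into a benzylic chloride is followed by Negishi coupling, in which zerovalent palladium bearing PPh3 inserts into the carbon–iodine bond far faster than into the carbon–bromine bond at 25 °C, so the bromide para to the new CH2 is kept for step 5.

Step 5
Reactants: 8 2-benzyloxy-1-[4-(benzyloxy)benzyl]-4-bromobenzene; 9 vinylboronic acid pinacol ester
Product: 10 2-benzyloxy-1-[4-(benzyloxy)benzyl]-4-vinylbenzene
Conditions: 9 (1.3 equiv), Pd(dppf)Cl2 (3 mol %), K2CO3, 1,4-dioxane/H2O, 85 °C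
Reagents that add atoms: none
Why: Suzuki–Miyaura coupling of an unhindered aryl bromide with a vinylboronate is a standard vinylation that leaves benzyl ethers and the diarylmethane untouched.

Step 6
Reactants: 3 1-benzyloxy-3-iodo-5-methoxybenzene; 6 4-(benzyloxy)benzyl chloride (two equivalents incorporated); 10 2-benzyloxy-1-[4-(benzyloxy)benzyl]-4-vinylbenzene
Product: 11 (E)-1-benzyloxy-2,4-bis[4-(benzyloxy)benzyl]-3-{2-[3-benzyloxy-4-(4-benzyloxybenzyl)phenyl]ethenyl}-5-methoxybenzene
Conditions: Pd(OAc)2 (10 mol %), P(2-furyl)3 (22 mol %), norbornene (3 equiv), Cs2CO3 (5 equiv), 10 (1.3 equiv), 6 (4 equiv, added in portions), MeCN, 85 °C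
Reagents that add atoms: none
Why: Proposed new method: zerovalent palladium should insert into the carbon–iodine bond of 3, norbornene carbopalladation and concerted metalation–deprotonation of the adjacent C–H give an aryl–norbornyl palladacycle of divalent palladium, SN2-type oxidative addition of chloride 6 raises it to tetravalent palladium, and reductive elimination forges the aryl–CH2 bond; because a free ortho C–H is still within reach, the same sequence repeats on the other side. With both ortho sites filled, steric strain drives β-carbon elimination of norbornene, and the resulting 2,6-dibenzylated arylpalladium species undergoes Mizoroki–Heck syn insertion and syn β-hydride elimination with styrene 10 to give the E alkene. The closest known reaction type is the Catellani ortho,ortho′-dialkylation of ortho-unsubstituted aryl iodides with primary alkyl halides and terminating Heck olefination; untested here are an electron-rich benzylic chloride as the electrophile and C–H bonds wedged between the palladated carbon and an alkoxy group. No ring is closed and no stereocentre is made, and the alkene geometry is erased in step 7. Selection of the iodide over the chloride by zerovalent palladium rests on the much faster insertion into the carbon–iodine bond, the weakly donating phosphine and the choice of a chloride instead of a bromide, while strained norbornene in excess outcompetes 10 for the first arylpalladium species so that premature Heck coupling is held back. The benzylic electrophile has no β-hydrogen, the alkoxy groups inductively acidify the flanked C–H bonds and can turn their alkyl residues toward C2–H, and unsubstituted norbornene is chosen because it favours the second palladation over early extrusion.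

Step 7
Reactants: 11 (E)-1-benzyloxy-2,4-bis[4-(benzyloxy)benzyl]-3-{2-[3-benzyloxy-4-(4-benzyloxybenzyl)phenyl]ethenyl}-5-methoxybenzene
Product: 12 2,4-bis(4-hydroxybenzyl)-3-{2-[3-hydroxy-4-(4-hydroxybenzyl)phenyl]ethyl}-5-methoxyphenol (CNP0207338.0)
Conditions: H2 (3 bar), Pd/C (10 wt %), THF/MeOH, 25 °C
Reagents that add atoms: none
Why: Heterogeneous catalytic hydrogenation adds H2 to the 1,2-disubstituted alkene and hydrogenolyses the five benzylic C–O bonds in the same flask, whereas the aryl methyl ether and the diarylmethane C–C bonds are stable to Pd/C at ambient temperature.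

Compound list
1 | 1-iodo-3,5-dimethoxybenzene | COc1cc(I)cc(OC)c1 | starting material
2 | 3-iodo-5-methoxyphenol | COc1cc(O)cc(I)c1 | intermediate
3 | 1-benzyloxy-3-iodo-5-methoxybenzene | COc1cc(I)cc(OCc2ccccc2)c1 | intermediate
4 | 5-bromo-2-iodophenol | Oc1cc(Br)ccc1I | starting material
5 | 2-benzyloxy-4-bromo-1-iodobenzene | Ic1ccc(Br)cc1OCc1ccccc1 | intermediate
6 | 4-(benzyloxy)benzyl chloride | ClCc1ccc(OCc2ccccc2)cc1 | starting material
7 | 4-(benzyloxy)benzylzinc chloride | Cl[Zn]Cc1ccc(OCc2ccccc2)cc1 | intermediate
8 | 2-benzyloxy-1-[4-(benzyloxy)benzyl]-4-bromobenzene | Brc1ccc(Cc2ccc(OCc3ccccc3)cc2)c(OCc2ccccc2)c1 | intermediate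
9 | vinylboronic acid pinacol ester | C=CB1OC(C)(C)C(C)(C)O1 | starting material
10 | 2-benzyloxy-1-[4-(benzyloxy)benzyl]-4-vinylbenzene | C=Cc1ccc(Cc2ccc(OCc3ccccc3)cc2)c(OCc2ccccc2)c1 | intermediate
11 | (E)-1-benzyloxy-2,4-bis[4-(benzyloxy)benzyl]-3-{2-[3-benzyloxy-4-(4-benzyloxybenzyl)phenyl]ethenyl}-5-methoxybenzene | COc1cc(OCc2ccccc2)c(Cc2ccc(OCc3ccccc3)cc2)c(/C=C/c2ccc(Cc3ccc(OCc4ccccc4)cc3)c(OCc3ccccc3)c2)c1Cc1ccc(OCc2ccccc2)cc1 | intermediate
12 | 2,4-bis(4-hydroxybenzyl)-3-{2-[3-hydroxy-4-(4-hydroxybenzyl)phenyl]ethyl}-5-methoxyphenol | COc1cc(O)c(Cc2ccc(O)cc2)c(CCc2ccc(Cc3ccc(O)cc3)c(O)c2)c1Cc1ccc(O)cc1 | target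

Total step count: 7
Longest linear sequence: 5 steps (steps 3, 4, 5, 6 and 7, from compound 4). The ring A branch (steps 1 and 2) joins at step 6.

Steps most likely to fail

Risk 1 (step 6). Three processes could defeat the step.
- The second palladation, at a C–H bond squeezed between the metal-bearing carbon and an alkoxy group, may lag behind norbornene extrusion, so that benzylation stops half-way.
- Zerovalent palladium may be drained by insertion into the benzylic chloride.
- The crowded arylpalladium species may attack the ring of its own ortho benzyl group instead of the styrene.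

The fallback uses known chemistry only. It sets out from 3, draws on 7 and 8, and returns at 11. Iodine–magnesium exchange with iPrMgCl·LiCl (THF, −20 °C) gives (3-benzyloxy-5-methoxyphenyl)magnesium chloride F1. Quenching with DMF gives 3-benzyloxy-5-methoxybenzaldehyde F2. Electrophilic dibromination (NBS, 2.1 equiv, MeCN) occurs at the two positions next to the formyl group, each para to an alkoxy group, and gives 3-benzyloxy-2,6-dibromo-5-methoxybenzaldehyde F3. Wittig methylenation (Ph3PCH3Br, KOtBu, THF) removes the aldehyde, which a benzylic zinc reagent would otherwise attack, and gives 1-benzyloxy-2,4-dibromo-5-methoxy-3-vinylbenzene F4. Twofold Negishi coupling with organozinc 7 (Pd(OAc)2, SPhos, THF, 50 °C) gives 1-benzyloxy-2,4-bis[4-(benzyloxy)benzyl]-5-methoxy-3-vinylbenzene F5. An ordinary Mizoroki–Heck coupling of F5 with bromide 8 (Pd(OAc)2, P(o-tolyl)3, K2CO3, DMF, 110 °C) then delivers 11.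

Risk 2 (step 4). Wurtz-type homocoupling may occur during zinc insertion into the electron-rich benzylic chloride. Halogen discrimination may also erode, so that the bromide couples as well.

The fallback replaces cross-coupling by polar addition and ionic deoxygenation. It sets out from 5 and returns at 8. Selective iodine–magnesium exchange with iPrMgCl·LiCl (THF, −20 °C), assisted by the neighbouring benzyloxy oxygen, gives (2-benzyloxy-4-bromophenyl)magnesium chloride F6. Addition to commercial 4-(benzyloxy)benzaldehyde (O=Cc1ccc(OCc2ccccc2)cc1) gives racemic (2-benzyloxy-4-bromophenyl)[4-(benzyloxy)phenyl]methanol F7. Ionic reduction of this doubly activated benzhydrol (Et3SiH, TFA, CH2Cl2, 0 °C) gives 8 and removes the transient stereocentre.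

Risk 3 (step 7). The alkene is shielded by the two ortho benzyl groups of ring A and may be saturated slowly or incompletely on the metal surface. Partly debenzylated material may also precipitate before reduction is finished.

The fallback separates the two events. It sets out from 11 and returns at 12. Concerted hydrogen transfer from diimide (TsNHNH2 in excess, NaOAc, DME/H2O, reflux) needs no catalyst surface. It gives 1-benzyloxy-2,4-bis[4-(benzyloxy)benzyl]-3-{2-[3-benzyloxy-4-(4-benzyloxybenzyl)phenyl]ethyl}-5-methoxybenzene F8. After chromatography, F8 undergoes plain hydrogenolysis of the benzyl ethers (H2, Pd(OH)2/C, THF/MeOH) to give 12.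

Further compounds
F1 | step 6 | (3-benzyloxy-5-methoxyphenyl)magnesium chloride | COc1cc([Mg]Cl)cc(OCc2ccccc2)c1
F2 | step 6 | 3-benzyloxy-5-methoxybenzaldehyde | COc1cc(C=O)cc(OCc2ccccc2)c1
F3 | step 6 | 3-benzyloxy-2,6-dibromo-5-methoxybenzaldehyde | COc1cc(OCc2ccccc2)c(Br)c(C=O)c1Br
F4 | step 6 | 1-benzyloxy-2,4-dibromo-5-methoxy-3-vinylbenzene | COc1cc(OCc2ccccc2)c(Br)c(C=C)c1Br
F5 | step 6 | 1-benzyloxy-2,4-bis[4-(benzyloxy)benzyl]-5-methoxy-3-vinylbenzene | COc1cc(OCc2ccccc2)c(Cc2ccc(OCc3ccccc3)cc2)c(C=C)c1Cc1ccc(OCc2ccccc2)cc1
F6 | step 4 | (2-benzyloxy-4-bromophenyl)magnesium chloride | Cl[Mg]c1ccc(Br)cc1OCc1ccccc1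
F7 | step 4 | (2-benzyloxy-4-bromophenyl)[4-(benzyloxy)phenyl]methanol (racemic) | OC(c1ccc(OCc2ccccc2)cc1)c1ccc(Br)cc1OCc1ccccc1
F8 | step 7 | 1-benzyloxy-2,4-bis[4-(benzyloxy)benzyl]-3-{2-[3-benzyloxy-4-(4-benzyloxybenzyl)phenyl]ethyl}-5-methoxybenzene | COc1cc(OCc2ccccc2)c(Cc2ccc(OCc3ccccc3)cc2)c(CCc2ccc(Cc3ccc(OCc4ccccc4)cc3)c(OCc3ccccc3)c2)c1Cc1ccc(OCc2ccccc2)cc1
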